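If a closed flask of starting material and free catalyst makes target for a while and then levels off, the first thing to ask is where the rest of the charge went.

| flask | starting material | free catalyst | target | time |
|---|---|---|---|---|
| maple | 0.250 M | 0.0250 M |  |  |
| ash | 0.150 M | 0.0250 M |  |  |
| birch | 0.250 M | 0.0750 M |  |  |
| oak | 0.250 M | 0.0250 M | 0.0750 M |  |
| alder | 0.620 M | 0.0250 M |  | 58 min |

| maple run: time / min | maple run: [target] / M | ash run: time / min | ash run: [target] / M | birch run: time / min | birch run: [target] / M | oak run: time / min | oak run: [target] / M |
|---|---|---|---|---|---|---|---|
| 2.6 | 0.0086 | 2.6 | 0.0040 | 2.6 | 0.0191 | 2.6 | 0.0816 |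
| 7.8 | 0.0293 | 7.8 | 0.0147 | 7.8 | 0.0671 | 7.8 | 0.1041 |
| 15 | 0.0500 | 15 | 0.0256 | 15 | 0.1033 | 15 | 0.1265 |
| 24 | 0.0670 | 24 | 0.0349 | 24 | 0.1231 | 24 | 0.1433 |
| 34 | 0.0775 | 34 | 0.0388 | 34 | 0.1340 | 34 | 0.1512 |
| 45 | 0.0797 | 45 | 0.0394 | 45 | 0.1388 | 45 | 0.1566 |
| 58 | 0.0840 | 58 | 0.0403 | 58 | 0.1407 | 58 | 0.1589 |

(scatter of a reading: 8 × 10⁻⁴ M)

- Overall: starting material -> target, with free catalyst as catalyst.
- Constant volume, constant temperature.
- Bound and free are read together.
- An order is taken over about fifteen percent of the charge, up and down.

1. the exponent of [free catalyst] in the starting rate at the charge of the maple run (at the point where two percent of the starting material have become target)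
2. the exponent of [starting material] in the starting rate at the charge of the maple run (at the point where two percent of the starting material have become target) (one fixed amount of target, the same in the runs compared)
3. target in the alder run at 58 min, as a share of the starting material charged

*What do you read first?* The end of each run, as a split of the charge. Maple ends with c(target) at 0.0840 M out of 0.250 M, so I take the end odds, target made at the last reading divided by the part of the charge that isn't target, 0.506 in maple. If two routes race for the starting material, this is their selectivity factor. Ash gives 0.367.

*Does target in the charge matter?* Oak starts with 0.0750 M of target and, counting its gain, reaches end odds of 0.505, which is about the same as maple.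

*And more catalyst?* Birch has 3.00 times the catalyst of maple and end odds of 1.29, which is 2.55 times those of maple. That suits a catalysed route racing a rival with a time constant of its own.

*Can you prove that rival? A dying catalyst also levels a run.* No, I have not separated the two from these readings, so the rival is my assumption.

*Then what do you expect of alder?* Multiply end odds by the charge to get a strength of the target route, 0.0551 M in ash and 0.127 M in maple. I assume a ceiling for a fixed amount of catalyst. A ceiling curve in the first power of the charge gives a negative ceiling, −0.134 M, so I use the square: the reciprocal of strength is a constant plus a term in one over the charge squared. Through ash and maple this gives a slope of 0.360 M and a constant of 2.14 /M, so a ceiling of 0.467 M. Alder then has end odds of 0.524, a share of 34.4%. The two orders I leave to the forecast.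

*And the forecast?* It reads the flask differently from me: “The maple plateau near 0.085 M, with most of the starting material left, shows the catalyst dies”. It gives 0.8 and 1.25 for the orders and 43% for alder, which is end odds of 0.754.

The simulation gives 0.71, 0.83 and 37.1%, so alder's end odds are 0.590.

    active catalyst + starting material ⇌ catalyst-substrate complex, settled at all times (0.5210 /M)
    catalyst-substrate complex + starting material ⇌ doubly bound catalyst, settled at all times (39.10 /M)
    doubly bound catalyst → target + catalyst-substrate complex (0.4590 /min)
    free catalyst → active catalyst (0.7680 /min)
    starting material → decomposed substrate (0.02862 /min)

In the alder run, free catalyst turned to active catalyst with a time constant of 1.30 min, and doubly bound catalyst then gave target at a ceiling of 0.0115 M/min. From the first minute, starting material also went to decomposed substrate, at 0.0177 M/min from the full charge, which is faster than that ceiling, with a time constant of 34.9 min. At 58 min alder's end odds stood at 0.590, while maple, with the same free catalyst, had reached 0.506 and birch, with 0.0750 M of free catalyst, 1.29.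

Readings and results are calculated for substances that don't exist; the scatter is artificial.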